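**Plan**

Numbering used below: ring carbons C1 (bears the aryl ether), C2=C3 (C3 carries the methyl), C4 (carbinol), C5 (CH2), C6 (carries the side chain); side chain C7 (CHMe), C8, C9 (C=O).
Cuts, in retrosynthetic order: the C=C next to the ether-bearing arene (boron-templated aldol with diketone 25); the allylic C1–OAr bond (palladium allylic etherification with vanillin); C9–isobutenyl (Weinreb ketone synthesis); the ring bond C5–C6 (enolate alkylation); C1–C2 (acylation of a Z-alkenyl Grignard reagent by a glutarate Weinreb amide).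
Enabling feature: C5 and C6 are each alpha to an oxygen-bearing ring carbon (C4–OH and C1–OAr), a 1,4-dioxygen pattern of like polarity. With C1 as a ketone, C6 is an enolate carbon; C5 is turned into the electrophile as the primary sulfonate of a glycerol-derived diol; the Z-configured C2=C3 bond holds both ends together for a six-membered closure.
Forward order: alkyne → Z-iodoalkene 7; half-ester → Weinreb amide 9; union to Z-enone 11; ring closure to cyclohexenone 13; ketone reduction, side-chain enone, aryl ether, curcuminoid.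
Stereochemistry: C4 from (S)-glyceraldehyde acetonide; C7 from methyl hydrogen (R)-3-methylglutarate; C6 relayed from C4 in the ring closure; C1 from axial hydride delivery, kept by double inversion at palladium; Z alkene from anti-carbomagnesiation; E styryl alkenes from the aldol condensations.

Key step: step 6

Assumption: the target is drawn as one keto–enol tautomer of the 1,3-diketone; the tautomers interconvert, so the diketone is built without fixing the position of the enol.

**Route**

Step 1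
Reactants: 1 (4S)-2,2-dimethyl-1,3-dioxolane-4-carbaldehyde (commercial)
Product: 3 (2R)-but-3-yne-1,2-diol, via (4R)-4-ethynyl-2,2-dimethyl-1,3-dioxolane 2 (not isolated)
Conditions: dimethyl (1-diazo-2-oxopropyl)phosphonate, K2CO3, MeOH, 0 °C → rt; then 2 M aq. HCl to pH 1, rt
Reagents that add atoms: dimethyl (1-diazo-2-oxopropyl)phosphonate COP(=O)(OC)C(=[N+]=[N-])C(C)=O
Why: Seyferth–Gilbert homologation with the Ohira–Bestmann reagent should turn the aldehyde into the terminal alkyne under mild base without epimerising the alpha-alkoxy centre, and acid hydrolysis of the acetonide in the same flask avoids isolating the volatile alkyne; the future C4 stereocentre is carried over from 1.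

Step 2
Reactants: 3 (2R)-but-3-yne-1,2-diol
Product: 5 (2R,3Z)-4-iodo-3-methylbut-3-ene-1,2-diol, via alkenylmagnesium bromide 4 (not isolated)
Conditions: MeMgBr (4 equiv), CuI (20 mol%), THF/Et2O, −10 °C → rt; then I2, −20 → 0 °C
Reagents that add atoms: methylmagnesium bromide C[Mg]Br; iodine II
Why: CuI-catalysed anti-carbomagnesiation of the propargylic alkoxide should place methyl on the alkyne carbon next to the carbinol and magnesium on the terminus inside a five-membered chelate, so iodinolysis gives the Z-iodoalkene with iodine cis to the carbinol carbon.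

Step 3
Reactants: 5 (2R,3Z)-4-iodo-3-methylbut-3-ene-1,2-diol
Product: 7 (2R,3Z)-2-{[tert-butyl(dimethyl)silyl]oxy}-4-iodo-3-methylbut-3-en-1-yl 4-methylbenzenesulfonate, via primary monotosylate 6 (not isolated)
Conditions: TsCl (1.05 equiv), Et3N, Bu2SnO (2 mol%), CH2Cl2, 0 °C → rt; then 2,6-lutidine, TBSOTf, −78 → 0 °C
Reagents that add atoms: 4-methylbenzenesulfonyl chloride Cc1ccc(cc1)S(Cl)(=O)=O; tert-butyldimethylsilyl trifluoromethanesulfonate CC(C)(C)[Si](C)(C)OS(=O)(=O)C(F)(F)F
Why: Tin-catalysed sulfonylation through the dibutylstannylene acetal should select the primary hydroxyl, and silylation of the remaining secondary allylic hydroxyl in the same flask gives the differentiated diol in which C5 is an electrophile.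

Step 4
Reactants: 8 (3R)-5-methoxy-3-methyl-5-oxopentanoic acid (methyl hydrogen (R)-3-methylglutarate, commercial)
Product: 9 methyl (3R)-5-[methoxy(methyl)amino]-3-methyl-5-oxopentanoate
Conditions: MeNHOMe·HCl, EDC·HCl, N-methylmorpholine, DMAP (cat.), CH2Cl2, 0 °C → rt
Reagents that add atoms: N,O-dimethylhydroxylamine hydrochloride CNOC.Cl
Why: Carbodiimide amide coupling converts the free acid arm into the Weinreb amide and leaves the methyl ester arm, which decides that the acid arm becomes the ring carbonyl C1; the C7 stereocentre comes from the enantiopure half-ester.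

Step 5
Reactants: 7 (2R,3Z)-2-{[tert-butyl(dimethyl)silyl]oxy}-4-iodo-3-methylbut-3-en-1-yl 4-methylbenzenesulfonate; 9 methyl (3R)-5-[methoxy(methyl)amino]-3-methyl-5-oxopentanoate
Product: 11 methyl (3R,6Z,8R)-8-{[tert-butyl(dimethyl)silyl]oxy}-3,7-dimethyl-9-[(4-methylbenzenesulfonyl)oxy]-5-oxonon-6-enoate, via alkenylmagnesium chloride 10 (not isolated)
Conditions: 7, iPrMgCl·LiCl (1.1 equiv), THF, −20 °C → rt; then 9, −40 → 0 °C; aq. NH4Cl
Reagents that add atoms: none
Why: Iodine–magnesium exchange proceeds with retention of alkene geometry, and the alkenyl Grignard reagent should add once to the Weinreb amide (stable chelated adduct) faster than to the methyl ester, giving the Z-enone (Weinreb ketone synthesis).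

Step 6
Reactants: 11 methyl (3R,6Z,8R)-8-{[tert-butyl(dimethyl)silyl]oxy}-3,7-dimethyl-9-[(4-methylbenzenesulfonyl)oxy]-5-oxonon-6-enoate
Product: 13 methyl (3S)-3-[(1R,5S)-5-{[tert-butyl(dimethyl)silyl]oxy}-4-methyl-2-oxocyclohex-3-en-1-yl]butanoate, via lithium dienolate 12 (not isolated)
Conditions: LiN(SiMe3)2 (1.05 equiv), THF (0.02 M), −78 °C; then −78 → 0 °C
Reagents that add atoms: none
Why: LiN(SiMe3)2 should remove an alpha' proton at C6 of the Z-enone under kinetic control to give the cross-conjugated lithium dienolate 12, whose enolate carbon displaces the primary tosylate at C5 in an intramolecular SN2 reaction. The closest known reaction type is the intramolecular C-alkylation of a ketone enolate by a sulfonate (cycloalkylation to a cyclohexenone). The six-membered ring closes in the 6-(enolendo)-exo-tet mode, which is geometrically possible only because the Z-configured C2=C3 bond holds C1 and C4 cis. The new stereocentre C6 is controlled by C4: in the half-chair transition state the silyloxy group sits pseudoaxial to avoid A1,2 strain with the C3 methyl and the side chain (cis to oxygen in the enolate of a vinyl ketone) becomes equatorial, which gives the 4,6-trans product; this is also the more stable C6 epimer, so any cis isomer can be funnelled to it through the enolate. The step needs alpha' over gamma deprotonation (kinetic amide base at −78 °C), C- over O-alkylation (lithium counter-ion in THF without dipolar cosolvent) and ketone over ester enolisation (acidity difference).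

Step 7
Reactants: 13 methyl (3S)-3-[(1R,5S)-5-{[tert-butyl(dimethyl)silyl]oxy}-4-methyl-2-oxocyclohex-3-en-1-yl]butanoate
Product: 14 methyl (3S)-3-[(1R,2R,5S)-5-{[tert-butyl(dimethyl)silyl]oxy}-2-hydroxy-4-methylcyclohex-3-en-1-yl]butanoate
Conditions: NaBH4, CeCl3·7H2O, MeOH, −40 °C
Reagents that add atoms: none
Why: Luche 1,2-reduction; axial hydride delivery to the half-chair with pseudoaxial C4–OTBS and equatorial C6 side chain should give the equatorial C1 alcohol, trans to the side chain and cis to the silyl ether (also the more stable alcohol).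

Step 8
Reactants: 14 methyl (3S)-3-[(1R,2R,5S)-5-{[tert-butyl(dimethyl)silyl]oxy}-2-hydroxy-4-methylcyclohex-3-en-1-yl]butanoate
Product: 16 (6S)-6-[(1R,2R,5S)-5-{[tert-butyl(dimethyl)silyl]oxy}-2-hydroxy-4-methylcyclohex-3-en-1-yl]-2-methylhept-2-en-4-one, via Weinreb amide 15 (not isolated)
Conditions: MeNHOMe·HCl, iPrMgCl, THF, −20 °C; then 2-methylprop-1-en-1-ylmagnesium bromide, −20 → 0 °C; aq. NH4Cl
Reagents that add atoms: 2-methylprop-1-en-1-ylmagnesium bromide CC(C)=C[Mg]Br
Why: One-pot aminolysis of the ester (or of any lactone formed from 14) by the chloromagnesium amide, then single Grignard addition to the Weinreb amide (Weinreb ketone synthesis), should give the beta,beta-dimethyl enone while the C1 magnesium alkoxide stays inert.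

Step 9
Reactants: 16 (6S)-6-[(1R,2R,5S)-5-{[tert-butyl(dimethyl)silyl]oxy}-2-hydroxy-4-methylcyclohex-3-en-1-yl]-2-methylhept-2-en-4-one
Product: 17 (1R,4S,6R)-4-{[tert-butyl(dimethyl)silyl]oxy}-3-methyl-6-[(2S)-6-methyl-4-oxohept-5-en-2-yl]cyclohex-2-en-1-yl methyl carbonate
Conditions: ClCO2Me, pyridine, DMAP (cat.), CH2Cl2, 0 °C
Reagents that add atoms: methyl chloroformate COC(Cl)=O
Why: Acylation of the secondary allylic alcohol gives the allylic carbonate needed for ionisation; no stereocentre is touched.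

Step 10
Reactants: 17 (1R,4S,6R)-4-{[tert-butyl(dimethyl)silyl]oxy}-3-methyl-6-[(2S)-6-methyl-4-oxohept-5-en-2-yl]cyclohex-2-en-1-yl methyl carbonate; 18 4-hydroxy-3-methoxybenzaldehyde (vanillin)
Product: 19 4-({(1R,4S,6R)-4-{[tert-butyl(dimethyl)silyl]oxy}-3-methyl-6-[(2S)-6-methyl-4-oxohept-5-en-2-yl]cyclohex-2-en-1-yl}oxy)-3-methoxybenzaldehyde
Conditions: Pd(PPh3)4 (5 mol%), THF, rt
Reagents that add atoms: none
Why: Tsuji–Trost allylic etherification: zerovalent palladium ionises the carbonate with inversion and the phenoxide of 18 (formed by the released methoxide) should attack the less hindered secondary allyl terminus C1 anti to palladium, so the ether forms with net retention at C1 and the alkene stays at C2=C3.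

Step 11
Reactants: 19 4-({(1R,4S,6R)-4-{[tert-butyl(dimethyl)silyl]oxy}-3-methyl-6-[(2S)-6-methyl-4-oxohept-5-en-2-yl]cyclohex-2-en-1-yl}oxy)-3-methoxybenzaldehyde
Product: 20 4-({(1R,4S,6R)-4-hydroxy-3-methyl-6-[(2S)-6-methyl-4-oxohept-5-en-2-yl]cyclohex-2-en-1-yl}oxy)-3-methoxybenzaldehyde
Conditions: Bu4NF, AcOH (1:1), THF, 0 °C → rt
Reagents that add atoms: none
Why: Fluoride-mediated desilylation buffered by acetic acid should free the C4 hydroxyl without enolising the ketone or touching the aldehyde and the allylic aryl ether.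

Step 12
Reactants: 21 pentane-2,4-dione; 22 4-hydroxybenzaldehyde
Product: 25 (3Z,5E)-4-hydroxy-6-(4-hydroxyphenyl)hexa-3,5-dien-2-one, via acetylacetone difluoroboron chelate 23 (not isolated), via styryl diketone difluoroboron chelate 24 (not isolated)
Conditions: 21 (3 equiv), BF3·OEt2 (3 equiv), toluene, 65 °C; then 22 (1 equiv), B(OnBu)3, n-BuNH2 (0.2 equiv, slow addition), 65 °C; then NaHC2O4/Na2C2O4 (pH about 6), MeOH/H2O, 65 °C
Reagents that add atoms: none
Why: Difluoroboron-templated aldol condensation (the BF2 variant of the Pabon reaction): BF3·OEt2 converts 21 into the 2,2-difluoro-1,3,2-dioxaborinine 23, which blocks the central methylene and acidifies the methyl groups, so that one methyl condenses with the aldehyde to the E-styryl chelate 24 while the excess of 21 limits double condensation; oxalate then takes the BF2 unit off and the free diketone is purified before the next step.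

Step 13
Reactants: 20 4-({(1R,4S,6R)-4-hydroxy-3-methyl-6-[(2S)-6-methyl-4-oxohept-5-en-2-yl]cyclohex-2-en-1-yl}oxy)-3-methoxybenzaldehyde; 25 (3Z,5E)-4-hydroxy-6-(4-hydroxyphenyl)hexa-3,5-dien-2-one
Product: 28 (1E,4Z,6E)-5-hydroxy-7-[4-({(1R,4S,6R)-4-hydroxy-3-methyl-6-[(2S)-6-methyl-4-oxohept-5-en-2-yl]cyclohex-2-en-1-yl}oxy)-3-methoxyphenyl]-1-(4-hydroxyphenyl)hepta-1,4,6-trien-3-one (Demethoxybisabolocurcumin Ether), via diketone dibutoxyboron chelate 26 (not isolated), via curcuminoid dibutoxyboron chelate 27 (not isolated)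
Conditions: 25, B2O3, B(OnBu)3, EtOAc, 70 °C; then 20, n-BuNH2 (0.3 equiv, slow addition), 70 °C; then 10% aq. AcOH, 40 °C
Reagents that add atoms: none
Why: Pabon aldol condensation: B2O3 and B(OnBu)3 should turn purified 25 into the dibutoxyboron chelate 26, whose remaining methyl group condenses with the aryl aldehyde to give the second E-styryl bond; mild acid hydrolysis of chelate 27 then frees the unsymmetrical curcuminoid, and the ring and side-chain stereocentres are not touched.

**Compound list**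

1 | (4S)-2,2-dimethyl-1,3-dioxolane-4-carbaldehyde | O=C[C@@H]1COC(C)(C)O1 | starting material
2 | (4R)-4-ethynyl-2,2-dimethyl-1,3-dioxolane | C#C[C@@H]1COC(C)(C)O1 | intermediate
3 | (2R)-but-3-yne-1,2-diol | C#C[C@@H](O)CO | intermediate
4 | (Z)-alkenylmagnesium bromide of 3 as its bis(bromomagnesium) alkoxide | Br[Mg]/C=C(C)\[C@@H](O[Mg]Br)CO[Mg]Br | intermediate
5 | (2R,3Z)-4-iodo-3-methylbut-3-ene-1,2-diol | I/C=C(C)\[C@@H](O)CO | intermediate
6 | (2R,3Z)-2-hydroxy-4-iodo-3-methylbut-3-en-1-yl 4-methylbenzenesulfonate | I/C=C(C)\[C@@H](O)COS(=O)(=O)c1ccc(C)cc1 | intermediate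
7 | (2R,3Z)-2-{[tert-butyl(dimethyl)silyl]oxy}-4-iodo-3-methylbut-3-en-1-yl 4-methylbenzenesulfonate | I/C=C(C)\[C@@H](O[Si](C)(C)C(C)(C)C)COS(=O)(=O)c1ccc(C)cc1 | intermediate
8 | (3R)-5-methoxy-3-methyl-5-oxopentanoic acid | COC(=O)C[C@H](C)CC(=O)O | starting material
9 | methyl (3R)-5-[methoxy(methyl)amino]-3-methyl-5-oxopentanoate | COC(=O)C[C@H](C)CC(=O)N(C)OC | intermediate
10 | (Z)-alkenylmagnesium chloride from 7 | Cl[Mg]/C=C(C)\[C@@H](O[Si](C)(C)C(C)(C)C)COS(=O)(=O)c1ccc(C)cc1 | intermediate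
11 | methyl (3R,6Z,8R)-8-{[tert-butyl(dimethyl)silyl]oxy}-3,7-dimethyl-9-[(4-methylbenzenesulfonyl)oxy]-5-oxonon-6-enoate | COC(=O)C[C@H](C)CC(=O)/C=C(C)\[C@@H](O[Si](C)(C)C(C)(C)C)COS(=O)(=O)c1ccc(C)cc1 | intermediate
12 | lithium cross-conjugated dienolate of 11 (enolate carbon C6, side chain cis to oxygen) | COC(=O)C[C@H](C)/C=C(\O[Li])/C=C(C)\[C@@H](O[Si](C)(C)C(C)(C)C)COS(=O)(=O)c1ccc(C)cc1 | intermediate
13 | methyl (3S)-3-[(1R,5S)-5-{[tert-butyl(dimethyl)silyl]oxy}-4-methyl-2-oxocyclohex-3-en-1-yl]butanoate | O=C1C=C(C)[C@@H](O[Si](C)(C)C(C)(C)C)C[C@@H]1[C@@H](C)CC(=O)OC | intermediate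
14 | methyl (3S)-3-[(1R,2R,5S)-5-{[tert-butyl(dimethyl)silyl]oxy}-2-hydroxy-4-methylcyclohex-3-en-1-yl]butanoate | O[C@H]1C=C(C)[C@@H](O[Si](C)(C)C(C)(C)C)C[C@@H]1[C@@H](C)CC(=O)OC | intermediate
15 | (3S)-3-[(1R,2R,5S)-5-{[tert-butyl(dimethyl)silyl]oxy}-2-hydroxy-4-methylcyclohex-3-en-1-yl]-N-methoxy-N-methylbutanamide | O[C@H]1C=C(C)[C@@H](O[Si](C)(C)C(C)(C)C)C[C@@H]1[C@@H](C)CC(=O)N(C)OC | intermediate
16 | (6S)-6-[(1R,2R,5S)-5-{[tert-butyl(dimethyl)silyl]oxy}-2-hydroxy-4-methylcyclohex-3-en-1-yl]-2-methylhept-2-en-4-one | O[C@H]1C=C(C)[C@@H](O[Si](C)(C)C(C)(C)C)C[C@@H]1[C@@H](C)CC(=O)C=C(C)C | intermediate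
17 | (1R,4S,6R)-4-{[tert-butyl(dimethyl)silyl]oxy}-3-methyl-6-[(2S)-6-methyl-4-oxohept-5-en-2-yl]cyclohex-2-en-1-yl methyl carbonate | COC(=O)O[C@H]1C=C(C)[C@@H](O[Si](C)(C)C(C)(C)C)C[C@@H]1[C@@H](C)CC(=O)C=C(C)C | intermediate
18 | 4-hydroxy-3-methoxybenzaldehyde | COc1cc(C=O)ccc1O | starting material
19 | 4-({(1R,4S,6R)-4-{[tert-butyl(dimethyl)silyl]oxy}-3-methyl-6-[(2S)-6-methyl-4-oxohept-5-en-2-yl]cyclohex-2-en-1-yl}oxy)-3-methoxybenzaldehyde | COc1cc(C=O)ccc1O[C@H]1C=C(C)[C@@H](O[Si](C)(C)C(C)(C)C)C[C@@H]1[C@@H](C)CC(=O)C=C(C)C | intermediate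
20 | 4-({(1R,4S,6R)-4-hydroxy-3-methyl-6-[(2S)-6-methyl-4-oxohept-5-en-2-yl]cyclohex-2-en-1-yl}oxy)-3-methoxybenzaldehyde | COc1cc(C=O)ccc1O[C@H]1C=C(C)[C@@H](O)C[C@@H]1[C@@H](C)CC(=O)C=C(C)C | intermediate
21 | pentane-2,4-dione | CC(=O)CC(C)=O | starting material
22 | 4-hydroxybenzaldehyde | O=Cc1ccc(O)cc1 | starting material
23 | 2,2-difluoro-4,6-dimethyl-1,3,2-dioxaborinine (difluoroboron chelate of 21) | CC1=CC(C)=[O+][B-](F)(F)O1 | intermediate
24 | 2,2-difluoro-4-[(E)-2-(4-hydroxyphenyl)ethenyl]-6-methyl-1,3,2-dioxaborinine (difluoroboron chelate of 25) | CC1=CC(/C=C/c2ccc(O)cc2)=[O+][B-](F)(F)O1 | intermediate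
25 | (3Z,5E)-4-hydroxy-6-(4-hydroxyphenyl)hexa-3,5-dien-2-one | CC(=O)/C=C(O)/C=C/c1ccc(O)cc1 | intermediate
26 | dibutoxyboron chelate of 25 (simplest formulation) | CCCCO[B-]1(OCCCC)OC(C)=CC(/C=C/c2ccc(O)cc2)=[O+]1 | intermediate
27 | dibutoxyboron chelate of 28 (simplest formulation) | CCCCO[B-]1(OCCCC)OC(/C=C/c2ccc(O)cc2)=CC(/C=C/c2ccc(O[C@H]3C=C(C)[C@@H](O)C[C@@H]3[C@@H](C)CC(=O)C=C(C)C)c(OC)c2)=[O+]1 | intermediate
28 | (1E,4Z,6E)-5-hydroxy-7-[4-({(1R,4S,6R)-4-hydroxy-3-methyl-6-[(2S)-6-methyl-4-oxohept-5-en-2-yl]cyclohex-2-en-1-yl}oxy)-3-methoxyphenyl]-1-(4-hydroxyphenyl)hepta-1,4,6-trien-3-one | COc1cc(/C=C/C(O)=C/C(=O)/C=C/c2ccc(O)cc2)ccc1O[C@H]1C=C(C)[C@@H](O)C[C@@H]1[C@@H](C)CC(=O)C=C(C)C | target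

**Count**

Total steps: 13. Longest linear sequence: 11 (steps 1, 2, 3, 5, 6, 7, 8, 9, 10, 11, 13).

**Steps most likely to fail**

Step 6 (ring closure). The dienolate may close through oxygen to a six-membered dienol ether, gamma-deprotonation may erode the Z geometry and the C4 configuration, or displacement at the beta-silyloxy carbon may be too slow. The fallback sets out from 5 and 8 and comes back at 13; it makes the C5–C6 bond between two molecules under ring control and closes the ring at C1–C2 instead. The ester arm of 8 is reduced and lactonised (LiBH4, THF; then aq. HCl) to (4S)-4-methyloxan-2-one F1, whose carbonyl is the later C1. Diol 5 is converted in one flask (Tf2O, 2,6-lutidine, CH2Cl2, −78 °C; then TBSOTf) into (2R,3Z)-2-{[tert-butyl(dimethyl)silyl]oxy}-4-iodo-3-methylbut-3-en-1-yl trifluoromethanesulfonate F2. The lithium enolate of F1 (LiN(iPr)2, THF, −78 °C) should be alkylated by F2 anti to the ring methyl group to give (3R,4S)-3-[(2S,3Z)-2-{[tert-butyl(dimethyl)silyl]oxy}-4-iodo-3-methylbut-3-en-1-yl]-4-methyloxan-2-one F3. Iodine–lithium exchange (t-BuLi, Et2O, −78 °C) and attack of the alkenyllithium on the lactone carbonyl then give (4S,6R)-4-{[tert-butyl(dimethyl)silyl]oxy}-6-[(2S)-4-hydroxybutan-2-yl]-3-methylcyclohex-2-en-1-one F4. Oxidation of the primary alcohol (TEMPO, PhI(OAc)2, MeCN/H2O) gives (3S)-3-[(1R,5S)-5-{[tert-butyl(dimethyl)silyl]oxy}-4-methyl-2-oxocyclohex-3-en-1-yl]butanoic acid F5, and esterification (Me3SiCHN2, MeOH/toluene) gives 13.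

Step 5 (fragment union). The iodine–magnesium exchange of the trisubstituted alkenyl iodide may be incomplete, the organomagnesium species may attack the tosylate, or it may add to the methyl ester as well. The fallback sets out from 7 and 8 and comes back at 11; it replaces the acylation by a chromium-mediated aldehyde coupling followed by oxidation. The acid arm of 8 is reduced (BH3·SMe2, THF, 0 °C) to methyl (3R)-5-hydroxy-3-methylpentanoate F6 and oxidised (Dess–Martin periodinane) to methyl (3R)-3-methyl-5-oxopentanoate F7. Nozaki–Hiyama–Kishi coupling of F7 with 7 (CrCl2, NiCl2 (cat.), DMSO, rt), which tolerates ester and tosylate, should give methyl (3R,6Z,8R)-8-{[tert-butyl(dimethyl)silyl]oxy}-5-hydroxy-3,7-dimethyl-9-[(4-methylbenzenesulfonyl)oxy]non-6-enoate F8 as both carbinol epimers. Oxidation of F8 (Dess–Martin periodinane) gives 11.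

Step 10 (aryl ether). The allylpalladium intermediate may lose a beta-hydrogen to give a diene, the phenoxide may attack the tertiary allyl terminus, or reversible ionisation of the product may erode the C1 configuration. The fallback sets out from 16 and comes back at 19; it replaces the palladium step by two Mitsunobu inversions. Reaction of 16 with 4-nitrobenzoic acid (PPh3, DIAD, THF) should give, with inversion, (1S,4S,6R)-4-{[tert-butyl(dimethyl)silyl]oxy}-3-methyl-6-[(2S)-6-methyl-4-oxohept-5-en-2-yl]cyclohex-2-en-1-yl 4-nitrobenzoate F9. Methanolysis (K2CO3, MeOH, 0 °C) gives (6S)-6-[(1R,2S,5S)-5-{[tert-butyl(dimethyl)silyl]oxy}-2-hydroxy-4-methylcyclohex-3-en-1-yl]-2-methylhept-2-en-4-one F10. A second Mitsunobu reaction of F10 with 18 (PPh3, DIAD, THF) inverts C1 again and gives 19.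

Further compounds
F1 | step 6 | (4S)-4-methyloxan-2-one | O=C1C[C@@H](C)CCO1
F2 | step 6 | (2R,3Z)-2-{[tert-butyl(dimethyl)silyl]oxy}-4-iodo-3-methylbut-3-en-1-yl trifluoromethanesulfonate | I/C=C(C)\[C@@H](O[Si](C)(C)C(C)(C)C)COS(=O)(=O)C(F)(F)F
F3 | step 6 | (3R,4S)-3-[(2S,3Z)-2-{[tert-butyl(dimethyl)silyl]oxy}-4-iodo-3-methylbut-3-en-1-yl]-4-methyloxan-2-one | O=C1OCC[C@H](C)[C@H]1C[C@H](O[Si](C)(C)C(C)(C)C)/C(C)=C\I
F4 | step 6 | (4S,6R)-4-{[tert-butyl(dimethyl)silyl]oxy}-6-[(2S)-4-hydroxybutan-2-yl]-3-methylcyclohex-2-en-1-one | O=C1C=C(C)[C@@H](O[Si](C)(C)C(C)(C)C)C[C@@H]1[C@@H](C)CCO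
F5 | step 6 | (3S)-3-[(1R,5S)-5-{[tert-butyl(dimethyl)silyl]oxy}-4-methyl-2-oxocyclohex-3-en-1-yl]butanoic acid | O=C1C=C(C)[C@@H](O[Si](C)(C)C(C)(C)C)C[C@@H]1[C@@H](C)CC(=O)O
F6 | step 5 | methyl (3R)-5-hydroxy-3-methylpentanoate | COC(=O)C[C@H](C)CCO
F7 | step 5 | methyl (3R)-3-methyl-5-oxopentanoate | COC(=O)C[C@H](C)CC=O
F8 | step 5 | methyl (3R,6Z,8R)-8-{[tert-butyl(dimethyl)silyl]oxy}-5-hydroxy-3,7-dimethyl-9-[(4-methylbenzenesulfonyl)oxy]non-6-enoate (both C5 epimers) | COC(=O)C[C@H](C)CC(O)/C=C(C)\[C@@H](O[Si](C)(C)C(C)(C)C)COS(=O)(=O)c1ccc(C)cc1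
F9 | step 10 | (1S,4S,6R)-4-{[tert-butyl(dimethyl)silyl]oxy}-3-methyl-6-[(2S)-6-methyl-4-oxohept-5-en-2-yl]cyclohex-2-en-1-yl 4-nitrobenzoate | O=C(O[C@@H]1C=C(C)[C@@H](O[Si](C)(C)C(C)(C)C)C[C@@H]1[C@@H](C)CC(=O)C=C(C)C)c1ccc(cc1)[N+](=O)[O-]
F10 | step 10 | (6S)-6-[(1R,2S,5S)-5-{[tert-butyl(dimethyl)silyl]oxy}-2-hydroxy-4-methylcyclohex-3-en-1-yl]-2-methylhept-2-en-4-one | O[C@@H]1C=C(C)[C@@H](O[Si](C)(C)C(C)(C)C)C[C@@H]1[C@@H](C)CC(=O)C=C(C)C
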